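**Plan**

- Retrosynthesis: the two benzyl ethers on the glycerol unit are removed last, and C9 and the ring B side chain are taken back to ethyl esters. C8–O4' and C7–C8 are then cut together, leaving ethyl diazoacetate, a ring B phenol and a ring A aldehyde. The aldehyde is cut at its O4–CH bond back to vanillin.
- Enabling feature: C8 is bonded to three different partners (O4' of ring B, the C7 carbinol on ring A, and C9). A carbene carbon that already carries C9 can therefore take up the phenol oxygen and the aldehyde carbon in one operation.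
- Forward order: no ring is formed. The ring A aldehyde, the ring B phenol and the C8–C9 unit are joined in step 4, then both esters are reduced and the benzyl groups removed.
- Stereochemistry: C7 and C8 are set together in step 4 as the anti (erythro) pair by a chiral Lewis acid made from Zr(OtBu)4 and a diiodo-BINOL. Later steps do not touch them; the C8 descriptor changes from S to R on ester reduction through substituent priority only.

Key step: step 4

Remark: which antipode of the BINOL ligand gives the (2S,3S) adduct with this substrate set cannot be read from precedent; a first run settles the choice.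

**Step 1**
Reactants: 1 vanillin; 2 1,3-bis(benzyloxy)propan-2-ol
Product: 3 4-{[1,3-bis(benzyloxy)propan-2-yl]oxy}-3-methoxybenzaldehyde
Conditions: PPh3, DIAD, THF, 0 °C to rt
Reagents that add atoms: none
Why: Mitsunobu etherification, in which the acidic para-formyl phenol displaces the alkoxyphosphonium of the secondary alcohol; the carbinol carbon is not a stereocentre, so inversion has no consequence.

**Step 2**
Reactants: 4 sinapic acid
Product: 5 ethyl (E)-3-(4-hydroxy-3,5-dimethoxyphenyl)prop-2-enoate
Conditions: EtOH, H2SO4 (cat.), reflux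
Reagents that add atoms: ethanol, CCO
Why: Fischer esterification in excess ethanol; the phenol and the cinnamate double bond are inert to these conditions.

**Step 3**
Reactants: 5 ethyl (E)-3-(4-hydroxy-3,5-dimethoxyphenyl)prop-2-enoate
Product: 6 ethyl 3-(4-hydroxy-3,5-dimethoxyphenyl)propanoate
Conditions: H2 (1 atm), 10% Pd/C, EtOAc, rt
Reagents that add atoms: none
Why: Catalytic hydrogenation of the conjugated alkene; the ester, the aryl ethers and the free phenol are unaffected at ambient pressure and temperature.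

**Step 4**
Reactants: 7 ethyl diazoacetate; 6 ethyl 3-(4-hydroxy-3,5-dimethoxyphenyl)propanoate; 3 4-{[1,3-bis(benzyloxy)propan-2-yl]oxy}-3-methoxybenzaldehyde
Product: 10 ethyl (2S,3S)-3-(4-{[1,3-bis(benzyloxy)propan-2-yl]oxy}-3-methoxyphenyl)-2-[4-(3-ethoxy-3-oxopropyl)-2,6-dimethoxyphenoxy]-3-hydroxypropanoate, via oxonium ylide 8 (not isolated), via enol 9 (not isolated)
Conditions: Rh2(OAc)4 (2 mol %), Zr(OtBu)4 (20 mol %), 3,3'-diiodo-BINOL (40 mol %; the antipode that gives the (2S,3S) adduct), 4 Å MS, CH2Cl2, 0 °C; 6 and 7 added together by syringe pump over six hours to 3 and the catalysts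
Reagents that add atoms: none
Why: Proposed new method: Rh2(OAc)4 takes N2 from 7, the phenol oxygen of 6 adds to the Rh2(OAc)4-bound carbene carbon to give oxonium ylide 8 in equilibrium with enol 9, and C8 of this species adds to aldehyde 3 held by the Zr(OtBu)4/3,3'-diiodo-BINOL complex, so that C8–O4' and C7–C8 form in one operation, ahead of the 1,2-proton shift that would end in the plain aryloxyacetate. The closest known reaction type is the three-component aldol-type trapping of alcohol-derived oxonium ylides from aryl diazoacetates with aldehydes under Rh2(OAc)4 and a chiral Lewis or Brønsted acid co-catalyst; an acceptor-only diazo ester, a 2,6-disubstituted phenol and an electron-rich aldehyde are each an extrapolation from it. No ring closes. C7 and C8 are set together in an open transition state in which the chiral Lewis acid holds the aldehyde and shields one of its faces; complexes of Zr(OtBu)4 with 3,3'-dihalo-BINOLs are known to steer Mukaiyama aldol additions to aryl aldehydes to the anti adduct whatever the enolate geometry, which is the ground for expecting the anti (2S,3S) isomer. The step needs C–C bond formation to outrun proton transfer and the diazo ester to meet Rh2(OAc)4 before it meets the activated aldehyde; slow addition keeps 6 and 7 at low concentration, the sieves deny the enol a proton shuttle, and Lewis acid activation makes up for the low electrophilicity of the 4-alkoxy-3-methoxybenzaldehyde.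

**Step 5**
Reactants: 10 ethyl (2S,3S)-3-(4-{[1,3-bis(benzyloxy)propan-2-yl]oxy}-3-methoxyphenyl)-2-[4-(3-ethoxy-3-oxopropyl)-2,6-dimethoxyphenoxy]-3-hydroxypropanoate
Product: 11 (1S,2R)-1-(4-{[1,3-bis(benzyloxy)propan-2-yl]oxy}-3-methoxyphenyl)-2-[4-(3-hydroxypropyl)-2,6-dimethoxyphenoxy]propane-1,3-diol
Conditions: LiBH4 (excess), THF, 0 °C to rt
Reagents that add atoms: none
Why: Hydride reduction of both esters to primary alcohols; the activated α-aryloxy ester should go quickly at 0 °C, before retro-aldol cleavage or C8 epimerisation can compete, the propanoate follows on warming, and neither stereocentre is touched.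

**Step 6**
Reactants: 11 (1S,2R)-1-(4-{[1,3-bis(benzyloxy)propan-2-yl]oxy}-3-methoxyphenyl)-2-[4-(3-hydroxypropyl)-2,6-dimethoxyphenoxy]propane-1,3-diol
Product: 12 (1S,2R)-1-{4-[(1,3-dihydroxypropan-2-yl)oxy]-3-methoxyphenyl}-2-[4-(3-hydroxypropyl)-2,6-dimethoxyphenoxy]propane-1,3-diol
Conditions: H2 (1 atm), 10% Pd/C, EtOAc–EtOH, rt
Reagents that add atoms: none
Why: Catalytic hydrogenolysis of the two primary benzyl ethers under neutral conditions, a debenzylation that is routinely run in the presence of the secondary benzylic alcohol of arylglycerol β-aryl ethers; C7 and C8 are not involved.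

**Compound list**

1 | vanillin (4-hydroxy-3-methoxybenzaldehyde) | COc1cc(C=O)ccc1O | starting material
2 | 1,3-bis(benzyloxy)propan-2-ol | OC(COCc1ccccc1)COCc1ccccc1 | starting material
3 | 4-{[1,3-bis(benzyloxy)propan-2-yl]oxy}-3-methoxybenzaldehyde (ring A aldehyde) | COc1cc(C=O)ccc1OC(COCc1ccccc1)COCc1ccccc1 | intermediate
4 | sinapic acid, (E)-3-(4-hydroxy-3,5-dimethoxyphenyl)prop-2-enoic acid | COc1cc(/C=C/C(=O)O)cc(OC)c1O | starting material
5 | ethyl (E)-3-(4-hydroxy-3,5-dimethoxyphenyl)prop-2-enoate | CCOC(=O)/C=C/c1cc(OC)c(O)c(OC)c1 | intermediate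
6 | ethyl 3-(4-hydroxy-3,5-dimethoxyphenyl)propanoate (ring B phenol) | CCOC(=O)CCc1cc(OC)c(O)c(OC)c1 | intermediate
7 | ethyl diazoacetate | CCOC(=O)C=[N+]=[N-] | starting material
8 | oxonium ylide from 6 and the carbene of 7, written as the free zwitterion (not isolated) | CCOC(=O)[CH-][OH+]c1c(OC)cc(CCC(=O)OCC)cc1OC | intermediate
9 | enol tautomer of 8, ethyl 3-{4-[(2-ethoxy-2-hydroxyethenyl)oxy]-3,5-dimethoxyphenyl}propanoate, double-bond geometry not defined (not isolated) | CCOC(O)=COc1c(OC)cc(CCC(=O)OCC)cc1OC | intermediate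
10 | ethyl (2S,3S)-3-(4-{[1,3-bis(benzyloxy)propan-2-yl]oxy}-3-methoxyphenyl)-2-[4-(3-ethoxy-3-oxopropyl)-2,6-dimethoxyphenoxy]-3-hydroxypropanoate (anti adduct) | COc1cc([C@H](O)[C@@H](C(=O)OCC)Oc2c(OC)cc(CCC(=O)OCC)cc2OC)ccc1OC(COCc1ccccc1)COCc1ccccc1 | intermediate
11 | (1S,2R)-1-(4-{[1,3-bis(benzyloxy)propan-2-yl]oxy}-3-methoxyphenyl)-2-[4-(3-hydroxypropyl)-2,6-dimethoxyphenoxy]propane-1,3-diol | COc1cc([C@H](O)[C@@H](CO)Oc2c(OC)cc(CCCO)cc2OC)ccc1OC(COCc1ccccc1)COCc1ccccc1 | intermediate
12 | (1S,2R)-1-{4-[(1,3-dihydroxypropan-2-yl)oxy]-3-methoxyphenyl}-2-[4-(3-hydroxypropyl)-2,6-dimethoxyphenoxy]propane-1,3-diol, the (7S,8R) erythro isomer | COc1cc([C@H](O)[C@@H](CO)Oc2c(OC)cc(CCCO)cc2OC)ccc1OC(CO)CO | target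

**Step count**

Total: 6 steps. Longest linear sequence: 5 steps (steps 2, 3, 4, 5 and 6, from sinapic acid).

**Steps most likely to fail**

Step 4 (proposed new method). Proton transfer within ylide 8 or enol 9 may outrun C–C bond formation, so that only O–H insertion occurs. The diazo ester may also add directly to the Lewis-acid-activated aldehyde, or the facial and anti/syn selectivity may be poor. The fallback uses known chemistry, sets out from 6 and returns to the route at 11. Phenol 6 would be O-alkylated (K2CO3, acetone, rt) with (R)-4-benzyl-3-(bromoacetyl)oxazolidin-2-one (O=C(CBr)N1C(=O)OC[C@H]1Cc1ccccc1) to give the aryloxyacetyl imide (R)-4-benzyl-3-{[4-(3-ethoxy-3-oxopropyl)-2,6-dimethoxyphenoxy]acetyl}oxazolidin-2-one F1. A MgCl2-catalysed anti-aldol addition of F1 to aldehyde 3 (MgCl2 10 mol %, Et3N, Me3SiCl, EtOAc, rt) runs through the chelated (Z)-enolate. It should set the α-centre on the face away from the benzyl group, as in alkylations of this auxiliary, and the carbinol centre anti to it. The expected product is the silylated adduct (R)-4-benzyl-3-[(2S,3S)-3-(4-{[1,3-bis(benzyloxy)propan-2-yl]oxy}-3-methoxyphenyl)-2-[4-(3-ethoxy-3-oxopropyl)-2,6-dimethoxyphenoxy]-3-(trimethylsilyloxy)propanoyl]oxazolidin-2-one F2. Buffered fluoride (Bu4NF/AcOH, THF, 0 °C) would free the hydroxy imide (R)-4-benzyl-3-[(2S,3S)-3-(4-{[1,3-bis(benzyloxy)propan-2-yl]oxy}-3-methoxyphenyl)-2-[4-(3-ethoxy-3-oxopropyl)-2,6-dimethoxyphenoxy]-3-hydroxypropanoyl]oxazolidin-2-one F3. LiBH4 (THF, 0 °C to rt) would then cleave the auxiliary reductively and reduce the side-chain ester in the same flask, arriving at 11.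

Step 1. Substitution at the secondary carbinol flanked by two benzyloxymethyl groups may be slow, and the alkoxyphosphonium may then be diverted to elimination or to alkylation of the hydrazide. The fallback sets out from 2 and returns at 3. The sodium alkoxide of 2 (NaH, DMF, 0 °C) would be treated with 4-fluoro-3-methoxybenzaldehyde (COc1cc(C=O)ccc1F) at 50 °C. This nucleophilic aromatic substitution para to the formyl group forms the same C–O bond at the arene carbon instead of at the hindered carbinol carbon and gives 3 directly; no compound outside the list is made on this path (F0).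

Step 6. Over-reduction may occur: the electron-rich benzylic C7–O bond may be hydrogenolysed before both aliphatic benzyl ethers are gone. The fallback replaces the benzyl ethers by an acid-labile acetal, so that no hydrogenation is needed once C7 is in place; it sets out from 1 and returns at 12. Vanillin 1 would be etherified under Mitsunobu conditions (PPh3, DIAD, THF) with 2,2-dimethyl-1,3-dioxan-5-ol (OC1COC(C)(C)OC1) to give 4-[(2,2-dimethyl-1,3-dioxan-5-yl)oxy]-3-methoxybenzaldehyde F4. Under the conditions of step 4, F4 with 6 and 7 should give ethyl (2S,3S)-3-{4-[(2,2-dimethyl-1,3-dioxan-5-yl)oxy]-3-methoxyphenyl}-2-[4-(3-ethoxy-3-oxopropyl)-2,6-dimethoxyphenoxy]-3-hydroxypropanoate F5. LiBH4 as in step 5 should give (1S,2R)-1-{4-[(2,2-dimethyl-1,3-dioxan-5-yl)oxy]-3-methoxyphenyl}-2-[4-(3-hydroxypropyl)-2,6-dimethoxyphenoxy]propane-1,3-diol F6. Hydrolysis of the acetonide in AcOH–H2O at rt would then give 12.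

**Further compounds**

F1 | step 4 | (R)-4-benzyl-3-{[4-(3-ethoxy-3-oxopropyl)-2,6-dimethoxyphenoxy]acetyl}oxazolidin-2-one | CCOC(=O)CCc1cc(OC)c(OCC(=O)N2C(=O)OC[C@H]2Cc2ccccc2)c(OC)c1
F2 | step 4 | (R)-4-benzyl-3-[(2S,3S)-3-(4-{[1,3-bis(benzyloxy)propan-2-yl]oxy}-3-methoxyphenyl)-2-[4-(3-ethoxy-3-oxopropyl)-2,6-dimethoxyphenoxy]-3-(trimethylsilyloxy)propanoyl]oxazolidin-2-one | COc1cc([C@H](O[Si](C)(C)C)[C@@H](C(=O)N3C(=O)OC[C@H]3Cc3ccccc3)Oc2c(OC)cc(CCC(=O)OCC)cc2OC)ccc1OC(COCc1ccccc1)COCc1ccccc1
F3 | step 4 | (R)-4-benzyl-3-[(2S,3S)-3-(4-{[1,3-bis(benzyloxy)propan-2-yl]oxy}-3-methoxyphenyl)-2-[4-(3-ethoxy-3-oxopropyl)-2,6-dimethoxyphenoxy]-3-hydroxypropanoyl]oxazolidin-2-one | COc1cc([C@H](O)[C@@H](C(=O)N3C(=O)OC[C@H]3Cc3ccccc3)Oc2c(OC)cc(CCC(=O)OCC)cc2OC)ccc1OC(COCc1ccccc1)COCc1ccccc1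
F0 | step 1 | none | none
F4 | step 6 | 4-[(2,2-dimethyl-1,3-dioxan-5-yl)oxy]-3-methoxybenzaldehyde | COc1cc(C=O)ccc1OC1COC(C)(C)OC1
F5 | step 6 | ethyl (2S,3S)-3-{4-[(2,2-dimethyl-1,3-dioxan-5-yl)oxy]-3-methoxyphenyl}-2-[4-(3-ethoxy-3-oxopropyl)-2,6-dimethoxyphenoxy]-3-hydroxypropanoate | COc1cc([C@H](O)[C@@H](C(=O)OCC)Oc2c(OC)cc(CCC(=O)OCC)cc2OC)ccc1OC1COC(C)(C)OC1
F6 | step 6 | (1S,2R)-1-{4-[(2,2-dimethyl-1,3-dioxan-5-yl)oxy]-3-methoxyphenyl}-2-[4-(3-hydroxypropyl)-2,6-dimethoxyphenoxy]propane-1,3-diol | COc1cc([C@H](O)[C@@H](CO)Oc2c(OC)cc(CCCO)cc2OC)ccc1OC1COC(C)(C)OC1
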